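**Remark.** Carotenoid numbering is used throughout: C1 is the gem-dimethyl ring carbon, C4 the oxygenated carbon, C5 the methyl-bearing carbon, C6 the ring carbon that carries the chain, C7 to C15 the chain, with primes for the half that ends in ring B. The all-E C10 dialdehyde 19 and the (2S,5S)-imidazolidinone salt are assumed to be purchasable.

## Analysis of the target

The target is a C40 carotenoid. An all-E nonaene chain (C7 to C7') with methyl branches at C9, C13, C13' and C9' joins two saturated 1,1,5-trimethylcyclohexane end groups, ring A with a secondary alcohol at C4 and ring B with a ketone at C4'. Ring A has three contiguous stereocentres, C4, C5 and C6 (all S), with hydroxyl, methyl and polyenyl groups all equatorial and the C5 methyl trans to both neighbours. Ring B has two, C5' and C6' (both S), with methyl and polyenyl groups trans and diequatorial. C5 and C6 have the same absolute configuration in both rings, so one ring building block can serve both ends, but the rings are too far apart for any relay and the block must be a single enantiomer. The polyene is sensitive to light, oxygen, acid and E/Z isomerisation, C5' can epimerise next to the ketone (trans is the stable arrangement), and the ring ketone must be kept out of the carbonyl chemistry that builds the chain. The main difficulty is C6, a tertiary stereocentre between the quaternary C1 and the substituted C5, which must be made with absolute control. The plan rests on reading C7 as an aldehyde carbon: ring B is then a γ-keto aldehyde whose C4 ketone and C7 aldehyde are 1,4-related through the C5–C6 bond, so that C5 and C6 are both α-carbons and both natural donors, a pair that polar chemistry cannot join but one-electron oxidation can.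

## Retrosynthetic reasoning

**C11=C12 and C11'=C12'.** Cutting C11=C12 divides 21 into the hydroxy phosphonium salt 14 and the C25 keto aldehyde 20. Cutting C11'=C12' divides 20 into the keto phosphonium salt 18 and the symmetrical dialdehyde 19. These disubstituted double bonds are chosen because each arises from an allylic ylide and a conjugated aldehyde, and a Z isomer at these positions is a hindered cis alkene that reverts to E on heating. Every stereocentre stays at least four bonds from the reacting atoms. The gain is a 15 + 10 + 15 convergence in which one ring building block is used twice. The forward reactions must condense 19 only once and must leave the ring ketone alone.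

**Both salts from one C15 compound.** Salts 14 and 18 are traced to the keto ester 11. For 14, hydride addition to the ketone creates the C4 stereocentre (12), the ester is reduced (13) and the allylic hydroxyl is exchanged for phosphorus. For 18, the ketone is masked as the ketal 15 so that the ester can be reduced (16) and the salt formed (17) before the ketone is released. The forward chemistry must deliver hydride axially to C4 and must tell ester from ketone.

**C7=C8.** In 11 this bond is cut by a Horner–Wadsworth–Emmons disconnection into the ring aldehyde 9 and the phosphonate 10. It is the first chain bond, and cutting it leaves the ring with C7 as a carbonyl carbon, the form in which the 1,4-dicarbonyl pattern appears. The forward reaction must olefinate the aldehyde without epimerising C6 and without touching the ketone.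

**C5–C6, the key disconnection.** Cutting this ring bond of 9 leads to the open-chain aldehyde 8, in which C4 is an enolsilane carbon. It is the only bond that joins the two stereocentres, so cutting it removes the ring and both stereocentres at once and leaves an achiral chain with the quaternary C1 in its middle. The other ring bonds would need stereocentres made beforehand or acyl-anion chemistry. In the forward direction two donor carbons must be joined oxidatively: a chiral secondary-amine catalyst turns the aldehyde into an enamine, one-electron oxidation makes C6 an acceptor, and the enolsilane carbon C5 closes the ring. That step must set C6 absolutely and C5 relative to it.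

**The precursor.** Aldehyde 8 comes from ester 7 by partial reduction; the aldehyde is released last because it would not survive the organometallic step. The enolsilane of 7 is cut at C5–H and O–Si to the vinyl ketone 5 and the silane 6. Conjugate hydrosilylation fixes both the position (towards C5, not C3) and the Z geometry of the enolsilane, which enolisation of an ethyl ketone could not. Ketone 5 comes from the allylic alcohol 4, whose C4–C5 bond is cut to the aldehyde 2 and the Grignard reagent 3. Aldehyde 2 is cut at C3–C4 by a hydroformylation disconnection to the commercial ester 1, which already holds C1 with its two methyl groups, C6 and C7.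

## Alternatives that were turned down

**Alternative 1:** The C6–C7 bond and the C5–methyl bond of the C15 dienyl ketone A1 are disconnected; the ring is bought. In the forward step the dienylborane A3 would add to 4,4-dimethylcyclohex-2-en-1-one A2 under [Rh(cod)Cl]2 and one enantiomer of BINAP. The boron enolate, activated with n-BuLi, would then be methylated by CH3I trans to the new substituent.
- For: it is by far the shortest route. One operation from a commercial ring gives A1 with C7 to C11, both stereocentres and the ketone in place, and rhodium-catalysed asymmetric 1,4-alkenylation of cyclohexenones is established.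
- Against: the β-carbon of A2 is neopentyl-like, next to the gem-dimethyl carbon, so insertion into the rhodium–dienyl bond must compete with protodeboronation of A3. The methylation depends on the enolate keeping its position; proton transfer to product ketone would lead to over-methylation or methylation on the other side.
- Comparison: on step count this alternative is clearly stronger, and its control of C6 is catalyst-based just as in the chosen plan. The chosen plan offers instead an intramolecular bond to the hindered C6 (a six-membered closure helped by the gem-dimethyl group), a C5 methyl group already in the chain so that no enolate alkylation is needed, and both ring stereocentres formed in one event.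

**Alternative 2:** The C1–C6 bond of ring A is disconnected in the sulfone A4. In the forward step Fe(acac)3 and PhSiH3 would transfer a hydrogen atom to the 1,1-disubstituted alkene of the acyclic E-vinyl sulfone A5, and the tertiary C1 radical would add 6-exo to C6. A chair with the C4 silyloxy and C5 methyl groups equatorial would set C6.
- For: radical conjugate additions started by hydrogen-atom transfer are a dependable way to make a quaternary carbon next to a tertiary one, the polarity is matched, the all-equatorial ring A array results directly, and the sulfone at C7 is a handle for Julia-type olefination.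
- Against: the C4 and C5 stereocentres must already be present in A5, so an asymmetric syn-selective aldol or crotylation sequence with protecting-group steps comes first. The sulfone carbanion at C7 sits beside two substituted ring carbons and is a poor nucleophile, and its olefination of a polyenal needs a reductive elimination. Ring B needs desilylation and oxidation.
- Comparison: the ring-forming reaction type is known and therefore more secure, and it builds the quaternary carbon that the chosen plan merely buys. The chosen plan offers catalyst-controlled creation of C5 and C6 from an achiral chain reached in five steps without chiral reagents or protecting groups, a keto intermediate common to both rings, and C7 at the aldehyde oxidation level.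

**Alternative 3:** The C4–C5 bond of the keto ester A6 is disconnected. In the forward step a chiral triazolium-derived carbene would turn the aldehyde carbon C4 of A7 into an acyl-anion equivalent that adds to C5 of the ethylidene ester, and the ester enolate would be protonated at C6.
- For: it is metal-free and redox-neutral, needs neither oxidant nor silyl group, and its ester product is configurationally more robust and easier to store than aldehyde 9.
- Against: the acceptor is an α-branched, β-methyl acrylate, a poor class for the Stetter reaction. The closure is endo with respect to the acceptor double bond (C5 and C6 both become ring atoms), whereas intramolecular Stetter reactions are reliable in the exo mode. C6 is set by protonation and not by C–C bond formation; since C5 equilibrates to trans with respect to C6, the configuration of the product finally rests on that protonation. The C7 ester must then be reduced to the aldehyde in the presence of the ketone, which costs protection and redox steps.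
- Comparison: it equals the chosen plan in making the ring and two stereocentres catalytically from an achiral chain and is stronger in the handling of its product. The chosen plan fixes C6 in the bond-forming event under face control by the catalyst and delivers C7 as the aldehyde for immediate olefination.

Key step: step 6

## Route

Step 1
Reactants: 1 methyl 3,3-dimethylpent-4-enoate
Product: 2 methyl 3,3-dimethyl-6-oxohexanoate
Conditions: Rh(acac)(CO)2 (0.5 mol %), Xantphos (1 mol %), CO/H2 (1:1, 10 bar), toluene, 80 °C
Reagents that add atoms: carbon monoxide, [C-]#[O+]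
Why: Hydroformylation; the quaternary carbon next to the alkene and the wide-bite-angle diphosphine both direct the formyl group to the terminal carbon, which forms the C3–C4 bond and the future C4 carbonyl carbon, and the ester is inert.

Step 2
Reactants: 2 methyl 3,3-dimethyl-6-oxohexanoate; 3 vinylmagnesium bromide
Product: 4 methyl 6-hydroxy-3,3-dimethyloct-7-enoate (racemic)
Conditions: THF, −78 °C; aq. NH4Cl
Reagents that add atoms: none
Why: Grignard 1,2-addition; at −78 °C the aldehyde reacts far faster than the methyl ester, which is also shielded by the neighbouring quaternary carbon, and the carbinol centre needs no control because it is oxidised in the next step.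

Step 3
Reactants: 4 methyl 6-hydroxy-3,3-dimethyloct-7-enoate
Product: 5 methyl 3,3-dimethyl-6-oxooct-7-enoate
Conditions: Dess–Martin periodinane, CH2Cl2, 0 °C to rt
Reagents that add atoms: none
Why: Dess–Martin oxidation of a secondary allylic alcohol under neutral conditions; the vinyl ketone is prone to polymerisation and conjugate addition and is used without delay.

Step 4
Reactants: 5 methyl 3,3-dimethyl-6-oxooct-7-enoate; 6 triethylsilane
Product: 7 methyl (Z)-3,3-dimethyl-6-(triethylsilyloxy)oct-6-enoate
Conditions: RhCl(PPh3)3 (1 mol %), THF, 50 °C
Reagents that add atoms: none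
Why: Rhodium-catalysed 1,4-hydrosilylation of an enone; hydride goes to the terminal carbon and silicon to oxygen through the s-cis enone, so the enolsilane forms only towards C5 and with Z geometry.

Step 5
Reactants: 7 methyl (Z)-3,3-dimethyl-6-(triethylsilyloxy)oct-6-enoate
Product: 8 (Z)-3,3-dimethyl-6-(triethylsilyloxy)oct-6-enal
Conditions: i-Bu2AlH (1.05 equiv), CH2Cl2, −78 °C; MeOH, then aq. potassium sodium tartrate
Reagents that add atoms: none
Why: Partial reduction of an ester to the aldehyde; the aluminium hemiacetal of the β,β-disubstituted ester should persist at −78 °C until the neutral work-up, and the enolsilane neither reacts with the hydride nor suffers in a tartrate work-up.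

Step 6
Reactants: 8 (Z)-3,3-dimethyl-6-(triethylsilyloxy)oct-6-enal
Product: 9 (1S,6S)-2,2,6-trimethyl-5-oxocyclohexane-1-carbaldehyde
Conditions: (2S,5S)-5-benzyl-2-tert-butyl-3-methylimidazolidin-4-one·CF3CO2H (20 mol %), H2O (3 equiv), 2,6-di-tert-butylpyridine (1 equiv), 0.1 M LiClO4, MeCN–DME, reticulated vitreous carbon anode, Pt cathode, undivided cell, constant current (ca. 2.2 F/mol, low current density), −20 °C; pH 7 work-up
Reagents that add atoms: none
Why: Proposed new method: condensation of 8 with the imidazolidinone gives an E-enamine that is the most electron-rich species in the cell, so the carbon anode removes one electron from it and the three-π-electron radical cation is an acceptor at C6; the tethered enolsilane attacks through C5, the α-silyloxy radical at C4 gives up a second electron, and transfer of the silyl group to water and hydrolysis of the iminium ion release 9 and the amine while protons are reduced at the cathode. The closest known reaction types are the amine-catalysed α-enolation of aldehydes by enolsilanes driven by (NH4)2Ce(NO3)6 and intramolecular anodic couplings of enol ethers. The ring closes by 6-endo-trig attack with respect to the enolsilane double bond (C4 and C5 both end in the ring) and exo with respect to the enamine; a five-membered closure onto C4 is excluded because it is polarity-mismatched and would leave an unstabilised radical at C5. C6 is controlled by the catalyst: the radical cation is turned away from the tert-butyl group and the benzyl group covers one face, so C5 bonds to the open Si face of C6, which for the (2S,5S) catalyst is predicted to give the 1S configuration of 9. C5 is controlled by a chair transition state in which the iminium arm is equatorial and the Z geometry of the enolsilane puts the methyl group equatorial, hence trans; this is also the more stable arrangement, so later equilibration at C5 converges on it. The step needs oxidation of the enamine in preference to the enolsilane and to the product, which the lower potential of the enamine, a low current density and the α-branching of 9 (slow to form an enamine again) should secure. It also needs the enolsilane to survive the ammonium salt and water, for which the triethylsilyl group, the pyridine buffer and −20 °C are chosen, and the gem-dimethyl group at C1 helps the chain to fold.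

Step 7
Reactants: 9 (1S,6S)-2,2,6-trimethyl-5-oxocyclohexane-1-carbaldehyde; 10 triethyl (E)-3-methyl-4-phosphonobut-2-enoate
Product: 11 ethyl (2E,4E)-3-methyl-5-[(1S,6S)-2,2,6-trimethyl-5-oxocyclohexyl]penta-2,4-dienoate
Conditions: 10 (1.3 equiv), LiN(SiMe3)2 (1.25 equiv), THF–DMPU, −78 °C; then freshly made 9, −78 to 0 °C
Reagents that add atoms: none
Why: Horner–Wadsworth–Emmons reaction; the preformed vinylogous phosphonate anion, with no excess amide base, attacks the aldehyde in preference to the hindered ketone and gives the E C7=C8 bond under the usual thermodynamic control, with C9=C10 staying mainly E; the C6 proton lies between a quaternary and a tertiary carbon and should be removed too slowly to compete.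

Step 8
Reactants: 11 ethyl (2E,4E)-3-methyl-5-[(1S,6S)-2,2,6-trimethyl-5-oxocyclohexyl]penta-2,4-dienoate
Product: 12 ethyl (2E,4E)-5-[(1S,5S,6S)-5-hydroxy-2,2,6-trimethylcyclohexyl]-3-methylpenta-2,4-dienoate
Conditions: NaBH4, CeCl3·7H2O, MeOH, −78 °C
Reagents that add atoms: none
Why: Luche reduction; the small hydride adds axially to C4 of the chair in which the C5 methyl and C6 dienyl groups are equatorial (the axial positions at C2 and C6 carry only hydrogen), giving the equatorial 4S alcohol trans to the methyl group, and the conjugated ester is untouched.

Step 9
Reactants: 12 ethyl (2E,4E)-5-[(1S,5S,6S)-5-hydroxy-2,2,6-trimethylcyclohexyl]-3-methylpenta-2,4-dienoate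
Product: 13 (2E,4E)-5-[(1S,5S,6S)-5-hydroxy-2,2,6-trimethylcyclohexyl]-3-methylpenta-2,4-dien-1-ol
Conditions: i-Bu2AlH (3.3 equiv), CH2Cl2, −78 to −20 °C; aq. potassium sodium tartrate
Reagents that add atoms: none
Why: 1,2-Reduction of a conjugated ester to the allylic alcohol by an aluminium hydride; the free hydroxyl only consumes one equivalent of reagent and no stereocentre is involved.

Step 10
Reactants: 13 (2E,4E)-5-[(1S,5S,6S)-5-hydroxy-2,2,6-trimethylcyclohexyl]-3-methylpenta-2,4-dien-1-ol
Product: 14 [(2E,4E)-5-[(1S,5S,6S)-5-hydroxy-2,2,6-trimethylcyclohexyl]-3-methylpenta-2,4-dien-1-yl]triphenylphosphonium bromide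
Conditions: PPh3·HBr (1.05 equiv), MeOH, 0 °C to rt
Reagents that add atoms: triphenylphosphine hydrobromide, [Br-].c1ccc(cc1)[PH+](c1ccccc1)c1ccccc1
Why: Phosphonium salt formation from an allylic alcohol; only the dienylic hydroxyl ionises under the mild acid, the pentadienyl cation is captured by the phosphine at its unhindered terminus C11, and the saturated secondary alcohol at C4 is inert.

Step 11
Reactants: 11 ethyl (2E,4E)-3-methyl-5-[(1S,6S)-2,2,6-trimethyl-5-oxocyclohexyl]penta-2,4-dienoate
Product: 15 ethyl (2E,4E)-3-methyl-5-[(6S,7S)-6,8,8-trimethyl-1,4-dioxaspiro[4.5]decan-7-yl]penta-2,4-dienoate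
Conditions: ethylene glycol (5 equiv), p-TsOH·H2O (5 mol %), benzene, reflux (Dean–Stark)
Reagents that add atoms: ethylene glycol, OCCO
Why: Acid-catalysed ketalisation with removal of water; it masks the ketone for the ester reduction, and any enolisation towards C5 under the acid returns the stable trans arrangement.

Step 12
Reactants: 15 ethyl (2E,4E)-3-methyl-5-[(6S,7S)-6,8,8-trimethyl-1,4-dioxaspiro[4.5]decan-7-yl]penta-2,4-dienoate
Product: 16 (2E,4E)-3-methyl-5-[(6S,7S)-6,8,8-trimethyl-1,4-dioxaspiro[4.5]decan-7-yl]penta-2,4-dien-1-ol
Conditions: i-Bu2AlH (2.3 equiv), CH2Cl2, −78 °C; aq. potassium sodium tartrate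
Reagents that add atoms: none
Why: 1,2-Reduction of the conjugated ester to the allylic alcohol; the ketal is stable to the hydride and to the non-acidic work-up.

Step 13
Reactants: 16 (2E,4E)-3-methyl-5-[(6S,7S)-6,8,8-trimethyl-1,4-dioxaspiro[4.5]decan-7-yl]penta-2,4-dien-1-ol
Product: 18 [(2E,4E)-3-methyl-5-[(1S,6S)-2,2,6-trimethyl-5-oxocyclohexyl]penta-2,4-dien-1-yl]triphenylphosphonium bromide, via ketal phosphonium bromide 17 (not isolated)
Conditions: PPh3·HBr (1.05 equiv), MeOH–CH2Cl2, 0 °C to rt; then 1 M aq. HBr (cat.), THF, rt
Reagents that add atoms: triphenylphosphine hydrobromide, [Br-].c1ccc(cc1)[PH+](c1ccccc1)c1ccccc1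
Why: Phosphonium salt formation from the allylic alcohol as in step 10, followed by acid hydrolysis of the ketal at a stage where only a diene and an acid-stable salt are present; C5' is epimerisable under the acid but trans is the stable arrangement.

Step 14
Reactants: 18 [(2E,4E)-3-methyl-5-[(1S,6S)-2,2,6-trimethyl-5-oxocyclohexyl]penta-2,4-dien-1-yl]triphenylphosphonium bromide; 19 (2E,4E,6E)-2,7-dimethylocta-2,4,6-trienedial
Product: 20 (2E,4E,6E,8E,10E,12E)-2,7,11-trimethyl-13-[(1S,6S)-2,2,6-trimethyl-5-oxocyclohexyl]trideca-2,4,6,8,10,12-hexaenal
Conditions: 19 (3 equiv), 1,2-epoxybutane, EtOH, reflux, Ar, dark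
Reagents that add atoms: none
Why: Wittig reaction under base-free conditions; the alkoxide formed when bromide opens the epoxide deprotonates 18 little by little, the allylic ylide condenses with one aldehyde group of 19 (used in excess so that single condensation prevails), the hindered ring ketone should not compete, and any Z isomer at the new C11'=C12' bond is a hindered cis alkene that should revert to E at reflux.

Step 15
Reactants: 14 [(2E,4E)-5-[(1S,5S,6S)-5-hydroxy-2,2,6-trimethylcyclohexyl]-3-methylpenta-2,4-dien-1-yl]triphenylphosphonium bromide; 20 (2E,4E,6E,8E,10E,12E)-2,7,11-trimethyl-13-[(1S,6S)-2,2,6-trimethyl-5-oxocyclohexyl]trideca-2,4,6,8,10,12-hexaenal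
Product: 21 (all-E,4S,5S,6S,5'S,6'S)-4-hydroxy-5,6,5',6'-tetrahydro-β,β-caroten-4'-one
Conditions: 14 (1.3 equiv), 1,2-epoxybutane, EtOH, reflux, Ar, dark; crystallisation of the all-E isomer
Reagents that add atoms: none
Why: Wittig reaction under the same base-free conditions; the free hydroxyl of 14 and the ketone of 20 are tolerated, the polyenal reacts in preference to the ketone, and the new C11=C12 bond should equilibrate to E at reflux, completing the C40 skeleton with all five stereocentres untouched.

## Compound list

1 | methyl 3,3-dimethylpent-4-enoate | C=CC(C)(C)CC(=O)OC | starting material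
2 | methyl 3,3-dimethyl-6-oxohexanoate | O=CCCC(C)(C)CC(=O)OC | intermediate
3 | vinylmagnesium bromide | C=C[Mg]Br | starting material
4 | methyl 6-hydroxy-3,3-dimethyloct-7-enoate (racemic) | C=CC(O)CCC(C)(C)CC(=O)OC | intermediate
5 | methyl 3,3-dimethyl-6-oxooct-7-enoate | C=CC(=O)CCC(C)(C)CC(=O)OC | intermediate
6 | triethylsilane | CC[SiH](CC)CC | starting material
7 | methyl (Z)-3,3-dimethyl-6-(triethylsilyloxy)oct-6-enoate | COC(=O)CC(C)(C)CC/C(O[Si](CC)(CC)CC)=C/C | intermediate
8 | (Z)-3,3-dimethyl-6-(triethylsilyloxy)oct-6-enal | O=CCC(C)(C)CC/C(O[Si](CC)(CC)CC)=C/C | intermediate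
9 | (1S,6S)-2,2,6-trimethyl-5-oxocyclohexane-1-carbaldehyde | O=C[C@H]1[C@H](C)C(=O)CCC1(C)C | intermediate
10 | triethyl (E)-3-methyl-4-phosphonobut-2-enoate | CCOC(=O)/C=C(C)/CP(=O)(OCC)OCC | starting material
11 | ethyl (2E,4E)-3-methyl-5-[(1S,6S)-2,2,6-trimethyl-5-oxocyclohexyl]penta-2,4-dienoate | CCOC(=O)/C=C(C)/C=C/[C@H]1[C@H](C)C(=O)CCC1(C)C | intermediate
12 | ethyl (2E,4E)-5-[(1S,5S,6S)-5-hydroxy-2,2,6-trimethylcyclohexyl]-3-methylpenta-2,4-dienoate | CCOC(=O)/C=C(C)/C=C/[C@H]1[C@H](C)[C@@H](O)CCC1(C)C | intermediate
13 | (2E,4E)-5-[(1S,5S,6S)-5-hydroxy-2,2,6-trimethylcyclohexyl]-3-methylpenta-2,4-dien-1-ol | OC/C=C(C)/C=C/[C@H]1[C@H](C)[C@@H](O)CCC1(C)C | intermediate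
14 | [(2E,4E)-5-[(1S,5S,6S)-5-hydroxy-2,2,6-trimethylcyclohexyl]-3-methylpenta-2,4-dien-1-yl]triphenylphosphonium bromide | [Br-].C(/C=C(C)/C=C/[C@H]1[C@H](C)[C@@H](O)CCC1(C)C)[P+](c2ccccc2)(c3ccccc3)c4ccccc4 | intermediate
15 | ethyl (2E,4E)-3-methyl-5-[(6S,7S)-6,8,8-trimethyl-1,4-dioxaspiro[4.5]decan-7-yl]penta-2,4-dienoate | CCOC(=O)/C=C(C)/C=C/[C@H]1[C@H](C)C2(OCCO2)CCC1(C)C | intermediate
16 | (2E,4E)-3-methyl-5-[(6S,7S)-6,8,8-trimethyl-1,4-dioxaspiro[4.5]decan-7-yl]penta-2,4-dien-1-ol | OC/C=C(C)/C=C/[C@H]1[C@H](C)C2(OCCO2)CCC1(C)C | intermediate
17 | [(2E,4E)-3-methyl-5-[(6S,7S)-6,8,8-trimethyl-1,4-dioxaspiro[4.5]decan-7-yl]penta-2,4-dien-1-yl]triphenylphosphonium bromide | [Br-].C(/C=C(C)/C=C/[C@H]1[C@H](C)C2(OCCO2)CCC1(C)C)[P+](c3ccccc3)(c4ccccc4)c5ccccc5 | intermediate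
18 | [(2E,4E)-3-methyl-5-[(1S,6S)-2,2,6-trimethyl-5-oxocyclohexyl]penta-2,4-dien-1-yl]triphenylphosphonium bromide | [Br-].C(/C=C(C)/C=C/[C@H]1[C@H](C)C(=O)CCC1(C)C)[P+](c2ccccc2)(c3ccccc3)c4ccccc4 | intermediate
19 | (2E,4E,6E)-2,7-dimethylocta-2,4,6-trienedial | O=C/C(C)=C/C=C/C=C(C)/C=O | starting material
20 | (2E,4E,6E,8E,10E,12E)-2,7,11-trimethyl-13-[(1S,6S)-2,2,6-trimethyl-5-oxocyclohexyl]trideca-2,4,6,8,10,12-hexaenal | O=C/C(C)=C/C=C/C=C(C)/C=C/C=C(C)/C=C/[C@H]1[C@H](C)C(=O)CCC1(C)C | intermediate
21 | (all-E,4S,5S,6S,5'S,6'S)-4-hydroxy-5,6,5',6'-tetrahydro-β,β-caroten-4'-one | CC(/C=C/C=C(C)/C=C/[C@H]1[C@H](C)[C@@H](O)CCC1(C)C)=C\C=C\C=C(C)\C=C\C=C(C)\C=C\[C@H]1[C@H](C)C(=O)CCC1(C)C | target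

## Step count and least certain steps

Total step count: 15. Longest linear sequence: 12 steps (steps 1 to 7, 11 to 13, 14 and 15).

**Step 6 (key step).** Three processes are most likely to fail it.
- Direct anodic oxidation of the enolsilane may compete with oxidation of the enamine, which is present only in catalytic amount.
- The enolsilane may be protodesilylated by the ammonium salt and water; the liberated ketone can then be attacked by the enamine carbon in an aldol closure to a cyclopentanol.
- Enamine formation from the β,β-disubstituted aldehyde may be slow, and the predicted facial sense rests on a model.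

Fallback by known chemistry, with the polarity of the same bond inverted, from 8 back to 9: N-bromosuccinimide in THF at −78 °C should convert the enolsilane of 8 into the α-bromo ketone 7-bromo-3,3-dimethyl-6-oxooctanal F1. F1 is then cyclised by photoredox organocatalytic α-alkylation of aldehydes with α-bromo carbonyl compounds, here in ring-closing mode (the same (2S,5S)-imidazolidinone as its CF3SO3H salt, Ru(bpy)3Cl2, 2,6-lutidine, DMF, visible light). The C5 radical formed by reductive C–Br cleavage adds to the enamine carbon C6 on the face left open by the benzyl group, and oxidation and hydrolysis of the α-amino radical give 9.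

**Step 7.** The phosphonate anion may enolise the aldehyde before olefination, with loss of configuration at C6, and the C9=C10 geometry may scramble. Fallback from 9 back to 11 without base: Takai olefination (CrCl2, CHI3, THF, 0 °C) should give the vinyl iodide (2S,3R)-3-[(E)-2-iodoethenyl]-2,4,4-trimethylcyclohexan-1-one F2. Stille coupling of F2 with ethyl (E)-3-(tributylstannyl)but-2-enoate (Pd(PPh3)4, CuI, DMF) then gives 11 with both double bonds defined.

**Step 14.** The symmetrical dialdehyde may condense twice, consuming 18 and giving a C40 diketone that is hard to separate. Fallback from 19 back to 20 with a desymmetrised C10 block: 19 is converted with one equivalent of 2,2-dimethylpropane-1,3-diol (pyridinium p-toluenesulfonate, CH2Cl2) into the mono-acetal (2E,4E,6E)-7-(5,5-dimethyl-1,3-dioxan-2-yl)-2-methylocta-2,4,6-trienal F3, with unchanged 19 and the bis-acetal recycled. Wittig reaction of F3 with 18 under the conditions of step 14 gives the keto acetal (2S,3S)-3-[(1E,3E,5E,7E,9E,11E)-12-(5,5-dimethyl-1,3-dioxan-2-yl)-3,7-dimethyltrideca-1,3,5,7,9,11-hexaenyl]-2,4,4-trimethylcyclohexan-1-one F4. Mild hydrolysis (aq. oxalic acid, acetone) releases 20.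

**Step 8.** Facial selectivity of hydride addition may be poor, with equatorial attack giving the axial alcohol. Fallback from 11 back to 12 by deliberate inversion: LiBH(s-Bu)3 (THF, −78 °C) should attack equatorially and give the axial alcohol ethyl (2E,4E)-5-[(1S,5R,6S)-5-hydroxy-2,2,6-trimethylcyclohexyl]-3-methylpenta-2,4-dienoate F5. Mitsunobu inversion with 4-nitrobenzoic acid (PPh3, diisopropyl azodicarboxylate) gives (1S,2S,3S)-3-[(1E,3E)-5-ethoxy-3-methyl-5-oxopenta-1,3-dienyl]-2,4,4-trimethylcyclohexyl 4-nitrobenzoate F6, and K2CO3 in EtOH releases 12.

**Step 5.** Over-reduction to the primary alcohol or incomplete conversion may occur if the aluminium hemiacetal does not persist. Fallback from 7 back to 8 through the alcohol: LiAlH4 (THF, 0 °C) gives (Z)-3,3-dimethyl-6-(triethylsilyloxy)oct-6-en-1-ol F7, and Parikh–Doering oxidation (SO3·pyridine, DMSO, i-Pr2NEt, 0 °C) gives 8 without acid.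

## Further compounds

F1 | step 6 | 7-bromo-3,3-dimethyl-6-oxooctanal (racemic at the bromine-bearing carbon) | CC(Br)C(=O)CCC(C)(C)CC=O
F2 | step 7 | (2S,3R)-3-[(E)-2-iodoethenyl]-2,4,4-trimethylcyclohexan-1-one | I/C=C/[C@H]1[C@H](C)C(=O)CCC1(C)C
F3 | step 14 | (2E,4E,6E)-7-(5,5-dimethyl-1,3-dioxan-2-yl)-2-methylocta-2,4,6-trienal | O=C/C(C)=C/C=C/C=C(C)/C1OCC(C)(C)CO1
F4 | step 14 | (2S,3S)-3-[(1E,3E,5E,7E,9E,11E)-12-(5,5-dimethyl-1,3-dioxan-2-yl)-3,7-dimethyltrideca-1,3,5,7,9,11-hexaenyl]-2,4,4-trimethylcyclohexan-1-one | CC1(C)COC(OC1)/C(C)=C/C=C/C=C(C)/C=C/C=C(C)/C=C/[C@H]2[C@H](C)C(=O)CCC2(C)C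
F5 | step 8 | ethyl (2E,4E)-5-[(1S,5R,6S)-5-hydroxy-2,2,6-trimethylcyclohexyl]-3-methylpenta-2,4-dienoate | CCOC(=O)/C=C(C)/C=C/[C@H]1[C@H](C)[C@H](O)CCC1(C)C
F6 | step 8 | (1S,2S,3S)-3-[(1E,3E)-5-ethoxy-3-methyl-5-oxopenta-1,3-dienyl]-2,4,4-trimethylcyclohexyl 4-nitrobenzoate | CCOC(=O)/C=C(C)/C=C/[C@H]1[C@H](C)[C@@H](OC(=O)c2ccc(cc2)[N+](=O)[O-])CCC1(C)C
F7 | step 5 | (Z)-3,3-dimethyl-6-(triethylsilyloxy)oct-6-en-1-ol | OCCC(C)(C)CC/C(O[Si](CC)(CC)CC)=C/C
A1 | alternative 1 | (2S,3S)-3-[(1E,3E)-5-(tert-butyldimethylsilyloxy)-3-methylpenta-1,3-dienyl]-2,4,4-trimethylcyclohexan-1-one | CC(C)(C)[Si](C)(C)OC/C=C(C)/C=C/[C@H]1[C@H](C)C(=O)CCC1(C)C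
A2 | alternative 1 | 4,4-dimethylcyclohex-2-en-1-one | CC1(C)CCC(=O)C=C1
A3 | alternative 1 | 9-[(1E,3E)-5-(tert-butyldimethylsilyloxy)-3-methylpenta-1,3-dienyl]-9-borabicyclo[3.3.1]nonane | CC(C)(C)[Si](C)(C)OC/C=C(C)/C=C/B1C2CCCC1CCC2
A4 | alternative 2 | tert-butyldimethyl{[(1S,2S,3S)-2,4,4-trimethyl-3-(phenylsulfonylmethyl)cyclohexyl]oxy}silane | O=S(=O)(c1ccccc1)C[C@H]1[C@H](C)[C@@H](O[Si](C)(C)C(C)(C)C)CCC1(C)C
A5 | alternative 2 | tert-butyl{[(1E,3S,4S)-3,7-dimethyl-1-(phenylsulfonyl)octa-1,7-dien-4-yl]oxy}dimethylsilane | O=S(=O)(c1ccccc1)/C=C/[C@H](C)[C@@H](O[Si](C)(C)C(C)(C)C)CCC(C)=C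
A6 | alternative 3 | methyl (1S,6S)-2,2,6-trimethyl-5-oxocyclohexane-1-carboxylate | COC(=O)[C@H]1[C@H](C)C(=O)CCC1(C)C
A7 | alternative 3 | methyl (E)-2-ethylidene-3,3-dimethyl-6-oxohexanoate | C/C=C(/C(=O)OC)C(C)(C)CCC=O
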